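(The readings were computed on assumed constants.)

South, the flask asked about, holds 0.57 M of starting material against 0.627 M of reagent and has been followed to 3.00 min. East holds the same reagent but half the starting material.

| setting | south | east | flask |
|---|---|---|---|
| starting material | 0.57 M | 0.28 M | 0.57 M |
| reagent | 0.627 M | 0.627 M | 0.627 M |
| remark | the very flask that is asked about, followed so far | run made earlier |  |
| time |  |  | 25 min |

| run | time / min | first product / % |
|---|---|---|
| south | 0.417 | 45.9 |
| south | 1.00 | 61.9 |
| south | 2.00 | 71.3 |
| south | 3.00 | 73.1 |
| east | 4.00 | 81.3 |
| east | 8.00 | 74.9 |
| east | 12.0 | 66.6 |
| east | 20.0 | 54.5 |

(each reading ± 1 percentage point)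

* when, up to 25 min, the flask holds most first product
* the amount of first product, in percent of the starting material charged, at that time
* the first time at which first product reaches 37 %, in the same percent, in min

- a reading or a percentage of first product counts all its forms, free or not

Taken alone, the main step, starting material + reagent → first product, has no maximum. The first south reading gives it a rate constant 3.13 /M/min, and with it first product reaches 37 % at 0.292 min.

Next comes a further step of first product with reagent. East falls from 81.3 % to 54.5 % between 4.00 min and 20.0 min. With its reagent frozen near 0.347 M, that reads as a loss constant 0.0720 /M/min. In this two-step picture gain and loss of first product both carry c(reagent), so it cancels: first product peaks where c(starting material)/c(first product) equals the selectivity factor, the loss constant over the main constant, read from these runs as 0.0230.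

Then the rest. South's 73.1 % at 3.00 min stands below east's 81.3 % at 4.00 min, but the two readings differ in charge and in time, so the percentage missing from south need not be starting material. The rise between the last two south readings, plus the loss, with reagent frozen near 0.215 M, suggests roughly 4.34 % starting material at 2.50 min, a rough figure given the scatter. By the factor the peak comes near 1.68 % starting material, which this estimate reaches at 3.90 min, with first product close to the last reading.

The forecast puts the maximum later, 77 % at 7 min, and gives 0.28 min for the level, expecting “a broad, flat maximum near 77% around 7 min”.

South gives 0.268 min for the level and its maximum, 73.3 %, at 4.26 min, earlier than the forecast's time.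

    starting material + reagent → first product (k = 0.0650 /M/s)
    reagent + first product → double product (k = 0.00120 /M/s)
    2 starting material → homo dimer (k = 0.0150 /M/s)
    crystals ⇌ first product, rate k4*(cs4 - [first product]) while solid is left; crystals form when [first product] > cs4 (solubility = 0.360 M, k = 4.40 /s)

At 4.26 min south holds 1.17 % starting material and 73.3 % first product, of which 10.1 % are crystals. Starting material over dissolved first product is then 0.0185, against the factor 0.0230 read from the runs. The neighbour charged with 0.25 M reagent ends at 25.0 min with 0.48 % of its reagent left and a ratio of 0.0655, still above the factor, and its best is 42.2 %.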